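## Retrosynthetic overview
1. Fertidin ⇒ C4 p-anisate of diol **14** ⇒ directed reduction of ketol **13** ⇐ C3/C3a retro-aldol/aldol equilibration of **12** ⇐ ring-closing metathesis of diene **10**, which forms the cycloheptene C6=C7.
2. Diene **10** ⇐ methallyl Grignard addition to aldehyde **8** ⇐ primary alcohol **7** ⇐ key step: photochemical Co–H (MHAT) radical allylation of exocyclic alkene **5**, which forms the C8–C8a bond and the quaternary C8a.
3. **5** ⇐ photodeconjugation and reduction of cyclopentene enal **3** ⇐ ozonolysis and aldol condensation of (R)-terpinen-4-ol **1**, the only chiral building block.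
4. Ring order: cyclopentane (aldol) → quaternary C8a (photo-MHAT) → cycloheptene (RCM) → C3/C3a reset.

Assumption: the target is the trans-fused (3R,3aS,4S,8aR) hydroazulene as drawn, and (R)-(−)-terpinen-4-ol is available enantiopure.

## Route

**Step 1**
Reactants: **1** (R)-(−)-terpinen-4-ol
Product: **2** (3R)-3-hydroxy-6-oxo-3-isopropylheptanal
Conditions: O3, CH2Cl2/MeOH 4:1, −78 °C; then Me2S, −78 °C → rt
Reagents that add atoms: ozone, [O-][O+]=O
Why: Ozonolysis cleaves the only alkene, and the tertiary carbinol (future C3) is not touched.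

**Step 2**
Reactants: **2**
Product: **3** (5S)-5-hydroxy-2-methyl-5-isopropylcyclopent-1-ene-1-carbaldehyde
Conditions: pyrrolidine (10 mol%), AcOH (10 mol%), CH2Cl2, 0 °C → rt
Reagents that add atoms: none
Why: Intramolecular aldol condensation: the aldehyde enamine attacks the methyl ketone in a 5-membered ring closure, then dehydrates to the conjugated enal. This builds the cyclopentane (C3a–C8a bond) with achiral amine catalysis and keeps C3.

**Step 3**
Reactants: **3**
Product: **4** (1R,5S)-5-hydroxy-2-methylidene-5-isopropylcyclopentane-1-carbaldehyde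
Conditions: hν (350 nm), degassed Et2O/MeOH 9:1, 10 °C
Reagents that add atoms: none
Why: Photodeconjugation: the excited Z-enal abstracts a γ-H from the cis methyl (1,5-HAT) to give a dienol, which is protonated at Cα from the face of the small OH. This puts CHO on the same face as the isopropyl group.

**Step 4**
Reactants: **4**
Product: **5** [(1S,5S)-5-hydroxy-2-methylidene-5-isopropylcyclopentyl]methanol
Conditions: NaBH4, MeOH, −20 °C, 10 min
Reagents that add atoms: none (adds H only)
Why: Fast aldehyde reduction locks the Cα stereocentre against re-conjugation to enal **3**.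

**Step 5 (key step)**
Reactants: **5** and **6** allyl phenyl sulfone
Product: **7** {(1S,2R…)-5-hydroxy-2-methyl-5-isopropyl-2-allylcyclopentyl}methanol, with allyl trans to CH2OH and Me cis to it
Conditions: Co(salen) (5 mol%), 9-mesityl-10-methylacridinium ClO4 (2 mol%), PhSiH3 (2 equiv), **6** (3 equiv), MeCN/EtOH 9:1, blue LEDs, 25 °C, 16 h
Reagents that add atoms: allyl phenyl sulfone, C=CCS(=O)(=O)c1ccccc1 (PhSiH3 supplies H only)
Why: Proposed new method: photogenerated Co(III)–H transfers H• to the CH2 terminus of the 1,1-disubstituted exocyclic alkene, giving a tertiary radical whose methyl is the former methylene. Addition to the allyl sulfone and β-elimination of PhSO2• then installs the allyl group, and the radical is attacked from the face anti to the CH2OH and i-Pr groups, both of which are on the top face. The closest known reactions are Fe–H/Co–H MHAT Giese-type couplings that form quaternary centres and Keck-type radical allylation with allyl sulfones. Photochemical Co–H allylation of a cyclopentylidene with two adjacent stereocentres has not been shown.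

**Step 6**
Reactants: **7**
Product: **8** aldehyde, same ring stereochemistry as **7**
Conditions: Dess–Martin periodinane (1.5 equiv), NaHCO3, CH2Cl2, 0 °C, 1 h
Reagents that add atoms: none
Why: Chemoselective oxidation of the primary alcohol; the tertiary OH and the terminal alkene are untouched.

**Step 7**
Reactants: **8** and **9** 2-methylallylmagnesium chloride
Product: **10** 1-[cyclopentyl]-3-methylbut-3-en-1-ol as a mixture of C1 epimers
Conditions: **9** (4 equiv), THF, −78 → 0 °C
Reagents that add atoms: 2-methylallylmagnesium chloride, C=C(C)C[Mg]Cl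
Why: Grignard addition to the aldehyde; the new carbinol becomes C4 and its configuration is irrelevant because it is oxidised in Step 9.

**Step 8**
Reactants: **10**
Product: **11** cycloheptene diol, a hydroazulene with C6=C7 and a C4 epimer mixture
Conditions: Hoveyda–Grubbs II (5 mol%), toluene (2 mM), 80 °C, 4 h
Reagents that add atoms: none (ethylene is lost)
Why: Ring-closing metathesis joins the allyl and methallyl alkenes to form the trisubstituted 7-membered ring, with C6 bearing the methyl as in the target.

**Step 9**
Reactants: **11**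
Product: **12** 3-hydroxy-6,8a-dimethyl-3-isopropyl-2,3,3a,5,8,8a-hexahydroazulen-4(1H)-one, C3-epimeric to the target (3S,3aR,8aR)
Conditions: Dess–Martin periodinane (2 equiv), NaHCO3, CH2Cl2, rt, 1 h
Reagents that add atoms: none
Why: The secondary C4 alcohol is oxidised selectively; the tertiary C3–OH is inert, and this step removes the C4 epimer mixture.

**Step 10**
Reactants: **12**
Product: **13** (3R,3aR,8aR)-3-hydroxy-6,8a-dimethyl-3-isopropyl-2,3,3a,5,8,8a-hexahydroazulen-4(1H)-one
Conditions: K2CO3 (0.3 equiv), MeOH, 0 °C → rt, 6 h, monitored and quenched at equilibrium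
Reagents that add atoms: none
Why: Retro-aldol/aldol equilibration of the β-hydroxy ketone resets C3/C3a to the thermodynamic ketol, with i-Pr anti to both the angular methyl and C4=O and C3–OH hydrogen-bonded to C4=O, which is the target's (3R,3aS) relative configuration. The quaternary C8a is untouched.

**Step 11**
Reactants: **13**
Product: **14** (3R,3aS,4S,8aR)-6,8a-dimethyl-3-isopropyl-1,2,3,3a,4,5,8,8a-octahydroazulene-3,4-diol
Conditions: Me4NBH(OAc)3 (5 equiv), MeCN/AcOH 1:1, −20 °C, 12 h
Reagents that add atoms: none (adds H only)
Why: Evans–Saksena-type directed reduction: the acetoxyborohydride binds the C3 tertiary OH and delivers hydride to C4=O from the face bearing C3, which sets the 4S carbinol anti to the angular methyl.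

**Step 12**
Reactants: **14** and **15** 4-methoxybenzoyl chloride
Product: **16** Fertidin, [(3R,3aS,4S,8aR)-3-hydroxy-6,8a-dimethyl-3-isopropyl-1,2,3,3a,4,5,8,8a-octahydroazulen-4-yl] 4-methoxybenzoate
Conditions: **15** (1.5 equiv), DMAP (0.2 equiv), Et3N (3 equiv), CH2Cl2, 0 °C → rt
Reagents that add atoms: 4-methoxybenzoyl chloride, COc1ccc(C(=O)Cl)cc1
Why: Acylation of the secondary C4–OH proceeds with retention; the hindered tertiary C3–OH next to the isopropyl group does not react.

## Compound list
1 | (1R)-4-methyl-1-(propan-2-yl)cyclohex-3-en-1-ol, (R)-(−)-terpinen-4-ol | CC1=CC[C@@](O)(C(C)C)CC1 | starting material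
2 | (3R)-3-hydroxy-6-oxo-3-isopropylheptanal | O=CC[C@@](O)(C(C)C)CCC(C)=O | intermediate
3 | (5S)-5-hydroxy-2-methyl-5-isopropylcyclopent-1-ene-1-carbaldehyde | O=CC1=C(C)CC[C@]1(O)C(C)C | intermediate
4 | (1R,5S)-5-hydroxy-2-methylidene-5-isopropylcyclopentane-1-carbaldehyde | O=C[C@@H]1C(=C)CC[C@]1(O)C(C)C | intermediate
5 | [(1S,5S)-5-hydroxy-2-methylidene-5-isopropylcyclopentyl]methanol | OC[C@@H]1C(=C)CC[C@]1(O)C(C)C | intermediate
6 | allyl phenyl sulfone | C=CCS(=O)(=O)c1ccccc1 | starting material
7 | {5-hydroxy-2-methyl-5-isopropyl-2-allylcyclopentyl}methanol; CH2OH and i-Pr on one face, allyl on the opposite face | OC[C@@H]1[C@@](C)(CC=C)CC[C@]1(O)C(C)C | intermediate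
8 | corresponding cyclopentanecarbaldehyde | O=C[C@@H]1[C@@](C)(CC=C)CC[C@]1(O)C(C)C | intermediate
9 | 2-methylallylmagnesium chloride | C=C(C)C[Mg]Cl | starting material
10 | 1-[cyclopentyl]-3-methylbut-3-en-1-ol (C1 epimers) | C=C(C)CC(O)[C@@H]1[C@@](C)(CC=C)CC[C@]1(O)C(C)C | intermediate
11 | 6,8a-dimethyl-3-isopropyl-octahydroazulene-3,4-diol (C3-epi; C4 epimers) | OC2CC(C)=CC[C@@]3(C)CC[C@](O)(C(C)C)[C@H]23 | intermediate
12 | (3S,3aR,8aR)-3-hydroxy-6,8a-dimethyl-3-isopropyl-hexahydroazulen-4(1H)-one | O=C2CC(C)=CC[C@@]3(C)CC[C@](O)(C(C)C)[C@H]23 | intermediate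
13 | (3R,3aR,8aR)-3-hydroxy-6,8a-dimethyl-3-isopropyl-hexahydroazulen-4(1H)-one | O=C2CC(C)=CC[C@@]3(C)CC[C@@](O)(C(C)C)[C@H]23 | intermediate
14 | (3R,3aS,4S,8aR)-6,8a-dimethyl-3-isopropyl-octahydroazulene-3,4-diol | O[C@H]2CC(C)=CC[C@@]3(C)CC[C@@](O)(C(C)C)[C@H]23 | intermediate
15 | 4-methoxybenzoyl chloride | COc1ccc(C(=O)Cl)cc1 | starting material
16 | Fertidin, (3R,3aS,4S,8aR)-4-(4-methoxybenzoyloxy)-6,8a-dimethyl-3-isopropyl-octahydroazulen-3-ol | COc1ccc(C(=O)O[C@H]2CC(C)=CC[C@@]3(C)CC[C@@](O)(C(C)C)[C@H]23)cc1 | target

## Totals
Total steps: 12. Longest linear sequence: 12 (no convergent branch; **6**, **9** and **15** are purchased reagents).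

## Three steps most likely to fail
1. **Step 5 (new photo-MHAT allylation).** Competing HAT on the product's terminal allyl alkene, or poor radical capture by the sulfone, would lower the yield.
   Fallback (known chemistry): Mukaiyama hydration of **5** (Co(acac)2, PhSiH3, O2) to the tertiary alcohol, primary-OH protection, selective oxalate formation at the less hindered tertiary OH, then photoredox deoxygenative allylation with an allyl sulfone.
2. **Step 10 (C3/C3a equilibration).** The base could instead isomerise the β,γ-alkene into conjugation or dehydrate the ketol, and the thermodynamic ring fusion may not be trans.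
   Fallback: force the retro-aldol (KOH, MeOH) to the isolated seco-diketone, then re-close with a chelation-controlled Ti-enolate aldol (TiCl4, Et3N, −78 °C).
3. **Step 3 (photodeconjugation).** Reconjugation to enal **3**, or protonation on the wrong face, would spoil the Cα stereocentre.
   Fallback: Luche reduction of **3**, then decatungstate/cobaloxime contra-thermodynamic photoisomerisation of the allylic alcohol to give **5** directly.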